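## Retrosynthetic overview

- The quinone is unveiled last by oxidising a para-methoxyphenol. The only ring is the benzene ring of the purchased aldehyde, carried through the whole route; no ring is constructed.
- The tiglate is disconnected at the ester C–O bond (tigloyl chloride plus the (S)-alcohol), and the prenyl terminus comes from cross-metathesis of an allyl carbinol with 2-methylbut-2-ene.
- Key C–C bond (carbinol carbon to CH2): asymmetric carbonyl allylation of a 2-arylacrolein with a pinene-derived allylborane, which sets the single stereocentre as (S).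
- The 2-arylacrolein comes from an arylacetaldehyde by Mannich methylenation; the arylacetaldehyde comes from an ortho-allylphenol by silylation and oxidative alkene cleavage.
- The ortho-allylphenol comes from an aromatic Claisen rearrangement of the allyl ether of 2,4-dimethoxy-3-methylphenol, itself made by Baeyer–Villiger oxidation of 2,4-dimethoxy-3-methylbenzaldehyde.

Assumption: the SMILES is read as (S) at the carbinol carbon with an (E)-2-methylbut-2-enoate (tiglate) ester; TBS = tert-butyldimethylsilyl.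

## Route

Step 1
Reactants: 1 2,4-dimethoxy-3-methylbenzaldehyde
Product: 3 2,4-dimethoxy-3-methylphenol, via aryl formate 2 (not isolated)
Conditions: mCPBA, CH2Cl2, 0 °C → rt; NaHCO3 wash; then K2CO3 (cat.), MeOH, rt
Reagents that add atoms: mCPBA (3-chloroperoxybenzoic acid), OOC(=O)c1cccc(Cl)c1
Why: Baeyer–Villiger (Dakin-type) oxidation, in which the electron-rich aryl group migrates to oxygen and the resulting formate is methanolysed to the phenol.

Step 2
Reactants: 3 2,4-dimethoxy-3-methylphenol; 4 allyl bromide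
Product: 5 1-(allyloxy)-2,4-dimethoxy-3-methylbenzene
Conditions: K2CO3, acetone, reflux
Reagents that add atoms: none
Why: Williamson ether synthesis, an SN2 O-alkylation of the phenoxide by a reactive allylic bromide.

Step 3
Reactants: 5 1-(allyloxy)-2,4-dimethoxy-3-methylbenzene
Product: 7 6-allyl-2,4-dimethoxy-3-methylphenol, via ortho-dienone 6 (not isolated)
Conditions: N,N-diethylaniline, 200 °C, sealed tube
Reagents that add atoms: none
Why: Aromatic Claisen rearrangement ([3,3]-sigmatropic) delivers the allyl group to the only free ortho carbon, since the other ortho and the para position carry methoxy groups, and tautomerisation restores the phenol.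

Step 4
Reactants: 7 6-allyl-2,4-dimethoxy-3-methylphenol
Product: 8 (6-allyl-2,4-dimethoxy-3-methylphenoxy)(tert-butyl)dimethylsilane
Conditions: TBSCl, imidazole, DMAP (cat.), DMF, 40 °C
Reagents that add atoms: TBSCl (tert-butyldimethylsilyl chloride), CC(C)(C)[Si](C)(C)Cl
Why: Imidazole-promoted O-silylation masks the phenol and keeps this oxygen distinct from the two methyl ethers, so the later quinone oxidation is regiodefined.

Step 5
Reactants: 8 (6-allyl-2,4-dimethoxy-3-methylphenoxy)(tert-butyl)dimethylsilane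
Product: 10 2-[2-(TBSO)-3,5-dimethoxy-4-methylphenyl]acetaldehyde, via vicinal diol 9 (not isolated)
Conditions: OsO4 (2 mol %), NaIO4, 2,6-lutidine, dioxane/H2O 3:1, rt; used crude
Reagents that add atoms: OsO4 (osmium tetroxide), O=[Os](=O)(=O)=O, whose oxygen is replenished by NaIO4 (sodium periodate), [Na+].[O-]I(=O)(=O)=O, and water, O
Why: Lemieux–Johnson oxidative cleavage (dihydroxylation then periodate glycol cleavage) of the only alkene present, with 2,6-lutidine suppressing over-oxidation of the arylacetaldehyde.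

Step 6
Reactants: 10 2-[2-(TBSO)-3,5-dimethoxy-4-methylphenyl]acetaldehyde; 11 N,N-dimethylmethyleneiminium iodide (Eschenmoser's salt)
Product: 13 2-[2-(TBSO)-3,5-dimethoxy-4-methylphenyl]prop-2-enal, via Mannich base 12 (not isolated)
Conditions: Et3N, CH2Cl2, rt; short silica plug, used at once
Reagents that add atoms: none
Why: Mannich reaction of the readily enolised arylacetaldehyde with the preformed iminium ion, followed by E1cB loss of dimethylamine, gives the α-methylene aldehyde.

Step 7
Reactants: 13 2-[2-(TBSO)-3,5-dimethoxy-4-methylphenyl]prop-2-enal; 14 (−)-B-methoxydiisopinocampheylborane (from (+)-α-pinene); 15 allylmagnesium bromide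
Product: 18 (3S)-2-[2-(TBSO)-3,5-dimethoxy-4-methylphenyl]hexa-1,5-dien-3-ol, via B-allyldiisopinocampheylborane 16 (not isolated), via O-borinate adduct 17 (not isolated)
Conditions: 14 (1.3 equiv), 15 (1.2 equiv), Et2O, 0 °C → rt, 1 h; then 13, −78 °C, 3 h; then NaBO3·4H2O, THF/H2O, rt
Reagents that add atoms: none
Why: Brown asymmetric allylboration (carbonyl allylation) proceeds through a closed chair transition state in which the isopinocampheyl groups from (+)-α-pinene direct allyl to the Si face of the aldehyde, which gives the (3S) carbinol because O > C2 > C4 > H.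

Step 8
Reactants: 18 (3S)-2-[2-(TBSO)-3,5-dimethoxy-4-methylphenyl]hexa-1,5-dien-3-ol; 19 2-methylbut-2-ene
Product: 20 (3S)-2-[2-(TBSO)-3,5-dimethoxy-4-methylphenyl]-6-methylhepta-1,5-dien-3-ol
Conditions: second-generation Grubbs catalyst (H2IMes)(PCy3)Cl2Ru=CHPh (5 mol %), 2-methylbut-2-ene/CH2Cl2 1:1, rt
Reagents that add atoms: none
Why: Olefin cross-metathesis converts only the monosubstituted alkene into the prenyl terminus, since the hindered 1,1-disubstituted aryl alkene is inert; it is run before acylation so that ring closure onto a tigloyl alkene cannot compete, and the stereocentre is untouched.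

Step 9
Reactants: 20 (3S)-2-[2-(TBSO)-3,5-dimethoxy-4-methylphenyl]-6-methylhepta-1,5-dien-3-ol; 21 tigloyl chloride ((2E)-2-methylbut-2-enoyl chloride)
Product: 22 (3S)-2-[2-(TBSO)-3,5-dimethoxy-4-methylphenyl]-6-methylhepta-1,5-dien-3-yl (2E)-2-methylbut-2-enoate
Conditions: pyridine, DMAP (0.2 equiv), CH2Cl2, 0 °C → rt
Reagents that add atoms: none
Why: DMAP-catalysed nucleophilic acyl substitution forms the O–acyl bond without breaking the C–O bond of the stereocentre, so (S) is retained, and the (E)-tiglate is the thermodynamically preferred geometry under the weak pyridine base.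

Step 10
Reactants: 22 (3S)-2-[2-(TBSO)-3,5-dimethoxy-4-methylphenyl]-6-methylhepta-1,5-dien-3-yl (2E)-2-methylbut-2-enoate
Product: 23 (3S)-2-(2-hydroxy-3,5-dimethoxy-4-methylphenyl)-6-methylhepta-1,5-dien-3-yl (2E)-2-methylbut-2-enoate
Conditions: Bu4NF (1.1 equiv), AcOH (1.2 equiv), THF, 0 °C, 15 min; used directly
Reagents that add atoms: none
Why: Fluoride-mediated desilylation of the aryl silyl ether is driven by Si–F bond formation, and the acetic acid buffer keeps the phenol protonated so the allylic tiglate is not attacked.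

Step 11
Reactants: 23 (3S)-2-(2-hydroxy-3,5-dimethoxy-4-methylphenyl)-6-methylhepta-1,5-dien-3-yl (2E)-2-methylbut-2-enoate
Product: 25 (3S)-2-(5-methoxy-4-methyl-3,6-dioxocyclohexa-1,4-dien-1-yl)-6-methylhepta-1,5-dien-3-yl (2E)-2-methylbut-2-enoate, via quinone hemiketal 24 (not isolated)
Conditions: PhI(OAc)2 (1.1 equiv), MeCN/H2O 2:1, 0 °C
Reagents that add atoms: water, O
Why: Oxidative dearomatisation of a para-methoxyphenol by the trivalent iodine reagent: water adds at the methoxy-bearing para carbon and the hemiketal loses methanol, so only the 1,4-quinone can form, while the alkenes, ester and stereocentre are inert.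

## Compound list

1 | 2,4-dimethoxy-3-methylbenzaldehyde | COc1ccc(C=O)c(OC)c1C | starting material
2 | 2,4-dimethoxy-3-methylphenyl formate | COc1ccc(OC=O)c(OC)c1C | intermediate
3 | 2,4-dimethoxy-3-methylphenol | COc1ccc(O)c(OC)c1C | intermediate
4 | allyl bromide (3-bromoprop-1-ene) | C=CCBr | starting material
5 | 1-(allyloxy)-2,4-dimethoxy-3-methylbenzene | C=CCOc1ccc(OC)c(C)c1OC | intermediate
6 | 6-allyl-2,4-dimethoxy-3-methylcyclohexa-2,4-dien-1-one (racemic) | C=CCC1C=C(OC)C(C)=C(OC)C1=O | intermediate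
7 | 6-allyl-2,4-dimethoxy-3-methylphenol | C=CCc1cc(OC)c(C)c(OC)c1O | intermediate
8 | (6-allyl-2,4-dimethoxy-3-methylphenoxy)(tert-butyl)dimethylsilane | C=CCc1cc(OC)c(C)c(OC)c1O[Si](C)(C)C(C)(C)C | intermediate
9 | 3-[2-(TBSO)-3,5-dimethoxy-4-methylphenyl]propane-1,2-diol (racemic) | OCC(O)Cc1cc(OC)c(C)c(OC)c1O[Si](C)(C)C(C)(C)C | intermediate
10 | 2-[2-(TBSO)-3,5-dimethoxy-4-methylphenyl]acetaldehyde | O=CCc1cc(OC)c(C)c(OC)c1O[Si](C)(C)C(C)(C)C | intermediate
11 | N,N-dimethylmethyleneiminium iodide (Eschenmoser's salt) | C=[N+](C)C.[I-] | starting material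
12 | 3-(dimethylamino)-2-[2-(TBSO)-3,5-dimethoxy-4-methylphenyl]propanal (racemic, formed as its hydroiodide) | CN(C)CC(C=O)c1cc(OC)c(C)c(OC)c1O[Si](C)(C)C(C)(C)C | intermediate
13 | 2-[2-(TBSO)-3,5-dimethoxy-4-methylphenyl]prop-2-enal | C=C(C=O)c1cc(OC)c(C)c(OC)c1O[Si](C)(C)C(C)(C)C | intermediate
14 | (−)-B-methoxydiisopinocampheylborane, from (+)-α-pinene | COB([C@@H]1C[C@@H]2C[C@H]([C@H]1C)C2(C)C)[C@@H]1C[C@@H]2C[C@H]([C@H]1C)C2(C)C | starting material
15 | allylmagnesium bromide | C=CC[Mg]Br | starting material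
16 | B-allyldiisopinocampheylborane (pinanyl groups as in 14) | C=CCB([C@@H]1C[C@@H]2C[C@H]([C@H]1C)C2(C)C)[C@@H]1C[C@@H]2C[C@H]([C@H]1C)C2(C)C | intermediate
17 | diisopinocampheylborinate ester of 18 | C=C(c1cc(OC)c(C)c(OC)c1O[Si](C)(C)C(C)(C)C)[C@H](CC=C)OB([C@@H]1C[C@@H]2C[C@H]([C@H]1C)C2(C)C)[C@@H]1C[C@@H]2C[C@H]([C@H]1C)C2(C)C | intermediate
18 | (3S)-2-[2-(TBSO)-3,5-dimethoxy-4-methylphenyl]hexa-1,5-dien-3-ol | C=C(c1cc(OC)c(C)c(OC)c1O[Si](C)(C)C(C)(C)C)[C@H](CC=C)O | intermediate
19 | 2-methylbut-2-ene | CC=C(C)C | starting material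
20 | (3S)-2-[2-(TBSO)-3,5-dimethoxy-4-methylphenyl]-6-methylhepta-1,5-dien-3-ol | C=C(c1cc(OC)c(C)c(OC)c1O[Si](C)(C)C(C)(C)C)[C@H](CC=C(C)C)O | intermediate
21 | tigloyl chloride, (2E)-2-methylbut-2-enoyl chloride | C/C=C(\C)C(Cl)=O | starting material
22 | (3S)-2-[2-(TBSO)-3,5-dimethoxy-4-methylphenyl]-6-methylhepta-1,5-dien-3-yl (2E)-2-methylbut-2-enoate | C=C(c1cc(OC)c(C)c(OC)c1O[Si](C)(C)C(C)(C)C)[C@H](CC=C(C)C)OC(=O)/C(C)=C/C | intermediate
23 | (3S)-2-(2-hydroxy-3,5-dimethoxy-4-methylphenyl)-6-methylhepta-1,5-dien-3-yl (2E)-2-methylbut-2-enoate | C=C(c1cc(OC)c(C)c(OC)c1O)[C@H](CC=C(C)C)OC(=O)/C(C)=C/C | intermediate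
24 | (3S)-2-(3-hydroxy-3,5-dimethoxy-4-methyl-6-oxocyclohexa-1,4-dien-1-yl)-6-methylhepta-1,5-dien-3-yl (2E)-2-methylbut-2-enoate (hemiketal carbon unassigned) | C=C(C1=CC(O)(OC)C(C)=C(OC)C1=O)[C@H](CC=C(C)C)OC(=O)/C(C)=C/C | intermediate
25 | (3S)-2-(5-methoxy-4-methyl-3,6-dioxocyclohexa-1,4-dien-1-yl)-6-methylhepta-1,5-dien-3-yl (2E)-2-methylbut-2-enoate | C=C(C1=CC(=O)C(C)=C(OC)C1=O)[C@H](CC=C(C)C)OC(=O)/C(C)=C/C | target

## Step count and risk

Total steps: 11. Longest linear sequence: 11 steps (1 → 25); all other inputs are purchased.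

The three steps most likely to fail:

**Step 6 (Mannich methylenation).** The 2-arylacrolein 13 can oligomerise or dimerise by hetero-Diels–Alder reaction before the reaction is complete. The fallback sets out from 10 and comes back at 13, moving the methylenation to the ester oxidation level, where the product is a stable acrylate. Pinnick oxidation of 10 (NaClO2, NaH2PO4, 2-methylbut-2-ene, tBuOH/H2O) gives [2-(TBSO)-3,5-dimethoxy-4-methylphenyl]acetic acid F1. Me3SiCHN2 in toluene/MeOH gives methyl [2-(TBSO)-3,5-dimethoxy-4-methylphenyl]acetate F2. Paraformaldehyde, K2CO3 and Bu4NI in toluene at 80 °C (aldol addition to formaldehyde, then dehydration) give methyl 2-[2-(TBSO)-3,5-dimethoxy-4-methylphenyl]acrylate F3. Reduction with iBu2AlH in CH2Cl2 at −78 °C gives the storable 2-[2-(TBSO)-3,5-dimethoxy-4-methylphenyl]prop-2-en-1-ol F4, which MnO2 in CH2Cl2 oxidises to 13 immediately before step 7.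

**Step 7 (asymmetric allylboration).** The hindered, sensitive α-aryl enal may give insufficient enantiomeric excess. The fallback sets out from 13 and comes back at 18; the same C–C bond is still made by carbonyl allylation, but the stereocentre is set by catalyst-controlled ketone reduction. Barbier allylation of 13 with allyl bromide 4 and Zn dust in THF/saturated aqueous NH4Cl gives racemic 2-[2-(TBSO)-3,5-dimethoxy-4-methylphenyl]hexa-1,5-dien-3-ol F5. Dess–Martin periodinane with NaHCO3 in CH2Cl2 at 0 °C gives 2-[2-(TBSO)-3,5-dimethoxy-4-methylphenyl]hexa-1,5-dien-3-one F6, which is used at once to avoid alkene migration. Corey–Bakshi–Shibata reduction with (R)-2-methyl-CBS-oxazaborolidine and catecholborane in toluene at −78 °C returns 18. With the 2-arylvinyl group as the large substituent, the (R)-catalyst gives the (S)-alcohol, the same sense in which the (S)-catalyst gives (R)-1-phenylethanol from acetophenone.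

**Step 11 (oxidation to the quinone).** Aqueous oxidation of the electron-rich phenol 23 could give ortho-quinone or over-oxidised material. The fallback sets out from 23 and comes back at 25, separating oxidation from unmasking. PhI(OAc)2 in anhydrous MeOH at 0 °C gives the isolable quinone monoketal (3S)-2-(3,3,5-trimethoxy-4-methyl-6-oxocyclohexa-1,4-dien-1-yl)-6-methylhepta-1,5-dien-3-yl (2E)-2-methylbut-2-enoate F7. Oxalic acid on wet silica in CH2Cl2 at rt then hydrolyses the ketal to 25.

Further compounds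
F1 | step 6 | [2-(TBSO)-3,5-dimethoxy-4-methylphenyl]acetic acid | OC(=O)Cc1cc(OC)c(C)c(OC)c1O[Si](C)(C)C(C)(C)C
F2 | step 6 | methyl [2-(TBSO)-3,5-dimethoxy-4-methylphenyl]acetate | COC(=O)Cc1cc(OC)c(C)c(OC)c1O[Si](C)(C)C(C)(C)C
F3 | step 6 | methyl 2-[2-(TBSO)-3,5-dimethoxy-4-methylphenyl]acrylate | C=C(C(=O)OC)c1cc(OC)c(C)c(OC)c1O[Si](C)(C)C(C)(C)C
F4 | step 6 | 2-[2-(TBSO)-3,5-dimethoxy-4-methylphenyl]prop-2-en-1-ol | C=C(CO)c1cc(OC)c(C)c(OC)c1O[Si](C)(C)C(C)(C)C
F5 | step 7 | racemic 2-[2-(TBSO)-3,5-dimethoxy-4-methylphenyl]hexa-1,5-dien-3-ol | C=C(c1cc(OC)c(C)c(OC)c1O[Si](C)(C)C(C)(C)C)C(O)CC=C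
F6 | step 7 | 2-[2-(TBSO)-3,5-dimethoxy-4-methylphenyl]hexa-1,5-dien-3-one | C=C(c1cc(OC)c(C)c(OC)c1O[Si](C)(C)C(C)(C)C)C(=O)CC=C
F7 | step 11 | (3S)-2-(3,3,5-trimethoxy-4-methyl-6-oxocyclohexa-1,4-dien-1-yl)-6-methylhepta-1,5-dien-3-yl (2E)-2-methylbut-2-enoate | C=C(C1=CC(OC)(OC)C(C)=C(OC)C1=O)[C@H](CC=C(C)C)OC(=O)/C(C)=C/C
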